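## Structural features

Vitrofolal B (19) is a 1-aryl-2-naphthol. Ring A (C4a, C5 to C8, C8a) and ring B (C1 to C4, C4a, C8a) form a naphthalene, and a 3,4-dimethoxyphenyl ring (ring C) is joined to C1 by one biaryl bond. Ring B carries the hydroxyl at C2 and the formyl group at C3; ring A carries a free hydroxyl at C7 and a methoxy group at C8. C8-OMe, C8a, C1-aryl, C2-OH and C3-CHO therefore form one crowded edge, with the aryl group peri to the methoxy group. The target has no stereocentre: the only stereocentres of the route are the neighbouring C1 and C2 of the dihydronaphthalene stage (12, 13), both become sp2 on aromatisation, and their relative configuration does not affect the outcome. The fragile parts are the salicylaldehyde unit, which is reducible under hydrogenolysis and so must be unveiled last, the two oxidation-prone phenols on an electron-rich naphthalene, and the distinction between free O7 and methylated O8. The real difficulty is regiochemical: ring B must close on the ring A carbon between the side chain and the methoxy group (C8a, ortho to OMe), whereas a vanillin-type ring normally closes para to that methoxy group and gives the 6,7-dioxygenated series. The key step exploits three features: C1 is benzylic to ring C, whose para methoxy group stabilises a cation there; C2 bears oxygen, which can arrive as the oxygen of a styrenyl epoxide; and C8a is ortho to the C8 methoxy group, so ring A can be the nucleophile once a bromine occupies the competing para carbon (C5). The bromine and the O7 benzyl group are then removed in a single hydrogenolysis.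

## Logic of the disconnections

19 to 18 to 17. No skeletal bond is cut; the C3 formyl carbon is traced back through the hydroxymethyl stage 18 to the methyl ester 17. The ester is what the chain-building condensation delivers, and it tolerates base, Lewis acid, oxidant and hydrogen, which an aldehyde would not. The gain is that the aldehyde exists only in the last step. The demand is a hydride reduction in the presence of two phenols, then an oxidant that takes the benzylic alcohol and leaves the naphthalenediol alone.

17 to 15 (through 16). The C5–H bond is traced back to C5–Br and the O7–H bond to O7–CH2Ph. The bromine is the regiochemical control element of the ring closure and the benzyl group masks the phenol through enolate and Lewis acid chemistry. Both go in one hydrogenolysis, so the control element costs no step. The demand is that ester, methyl ethers and naphthalene stay inert, which is why this is done at the ester stage.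

15 to 13 (through 14). This is a retro-aromatisation: the naphthol is the enol of ketone 14, which comes from oxidation of the C2 carbinol of 13. It uncovers sp3 centres at C1 and C2, so the C1–C8a bond becomes accessible to cation chemistry while the C2 oxygen is already in place. The demand is that oxidation must beat acid- or base-induced loss of the C2 oxygen, which would aromatise ring B without it.

13 to 12. The C1–C8a bond is cut. C1 is a benzylic cation synthon stabilised by ring C, C8a is an arene nucleophile ortho to a methoxy group, and the vicinal C2 hydroxyl is the retron of an epoxide. Ring B is opened and the crowded C8/C8a/C1 junction is reduced to an acyclic chain. The demands are closure at C8a and not at the brominated carbon, a cis relation of ring A and the epoxide across the acrylate double bond, capture of the cation before any 1,2-shift, and survival of the product under the acid.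

12 to 11. Both epoxide C–O bonds are cut back to the E styrenyl alkene. The two alkenes of 11 differ sharply in electron demand, so an electrophilic oxygen donor should select the styrenyl one. The demand is neutral, acid-free oxygen transfer, because 12 is an acid-labile aryl vinyl epoxide.

11 to 7 plus 2 (through 8, 9 and 10). The C3=C4 double bond (naphthalene numbering) is cut as an aldol condensation retron. This splits the chain into two halves of similar size, one carrying ring A and one carrying ring C with C1 to C3. The demands are reaction of dienolate 8 at its α carbon and an elimination from 10 that places ring A trans to the ester (E), the geometry that later holds ring A beside the epoxide.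

7 to 6 to 4 plus 3 (through 5). The ester O–CH3 bond is cut, then the styrenyl C1=C2 double bond as a Wittig retron. The demand is the E alkene and retention of the double bond in the β,γ position.

2 to 1. The O7–benzyl bond is cut; the bromine is already present in 1.

## Other disconnections considered

Alternative 1: The cut is through two ring bonds of ring C (C1'–C2' and C5'–C6'), so that ring C is built on a finished naphthalene. In the forward key step the 1-ethynylnaphthalene A2 and 2,3-dimethoxybuta-1,3-diene A3 combine under cobalt catalysis (CoBr2(dppe) reduced by zinc powder, ZnI2 as activator) in a formal [4+2] cycloaddition to the cyclohexa-1,4-diene A1, which a later dehydrogenation would turn into the dimethoxyphenyl ring.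
- In its favour: it is convergent, catalytic and neutral; the symmetrical diene leaves no regiochemical question in ring C; there is no cation, no transient stereocentre and no blocking halogen. On these mechanistic points it is the equal or the better of the chosen plan.
- Against it here: ring C is the one part of the target that can be bought intact (in 4), so the step spends effort where none is needed. The real problem, ring B with the 7,8-oxygenation of ring A, is shifted into the preparation of A2, a differentially protected 2,7,8-trioxygenated naphthalene that still needs C1 functionalisation and alkynylation. The alkyne of A2 sits between the C2 acetal and the peri C8 methoxy group, a hindered site for cobalt. A1 is an acid-labile bis-enol ether.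
- A1 also has no carbon at C3. The formyl group would have to come from a directed ortho-lithiation with competing metalation sites, and the final debenzylation would then run in the presence of the aldehyde.
- Step economy: four operations after A1 (aromatisation, formylation, two deprotections) plus the synthesis of A2 are expected to exceed the ten steps of the chosen plan.

Alternative 2: The cut is through C1–C8a and C2–C3. In the forward key step photolysis of the diazo ketone A5 triggers a Wolff rearrangement in which the ring A aryl migrates to the carbene carbon and gives the diaryl ketene A6. A 6π electrocyclisation of A6 over the ketene C=C, the C8a=C4a bond and the ortho E alkene, followed by tautomerisation, gives the naphthol A4.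
- In its favour: two bonds of ring B form in one operation; A4 is already aromatic with the C2 hydroxyl in place; and the position of ring closure is dictated by the substitution of ring A, with no cation and no blocking atom. On regiochemical security and on the redox state of ring B it is better than the chosen plan.
- Its endgame (debenzylation, desilylation, benzylic oxidation) is one step shorter than the four steps that follow 13.
- Against it here: A5 needs a ring A with four contiguous substituents (alkenyl, acyl, methoxy, benzyloxy). The crowded carbon between side chain and methoxy group must therefore be functionalised early by directed metalation or a halogenated building block, then a deoxybenzoin assembled and a diazo group transferred.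
- The acyl carbene and the ketene have competing exits (cyclopropanation or [2+2] addition with the ortho alkene, capture by adventitious nucleophiles, photoisomerisation of the alkene), and the electrocyclisation has to break the aromaticity of ring A temporarily.
- On balance the key step is more elegant and at least as defensible mechanistically, but the precursor is estimated at eight or nine steps against five for 12, so the total is longer.

Alternative 3: The cut is through C2–C3 and C3–C4, so that C3 is inserted with its carboxylate. In the forward key step BF3·OEt2 promotes addition of ethyl diazoacetate A9 to the carbonyl of the 1-aryl-2-indanone A8, and a 1,2-shift of the methylene carbon with loss of nitrogen expands the ring to the β-keto ester A7 (enol form).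
- In its favour: C3 and its carbon substituent arrive together; C1–C8a and the C1–aryl bond exist beforehand, so arene nucleophilicity is not an issue; no blocking group is needed. On these points it is the equal or the better.
- A7 is one dehydrogenation away from a 2-naphthol-3-carboxylate of the same type as 16, so its endgame equals that of the chosen plan in length.
- Against it here: the migrating group must be the methylene and not the aryl-bearing benzylic carbon, and both are benzylic. A8 is enolised very easily at its doubly benzylic C1 and is prone to self-condensation and autoxidation under a Lewis acid.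
- Making A8 needs the aryl group on the α carbon next to the methoxy-bearing ring position and not on the remote one. This is the same regiochemical problem as in the chosen plan, without a blocking-group answer.
- Four steps would follow A7 and six or seven are estimated before A8, so the route is longer.

Key step: step 6

Assumption: LiN(i-Pr)2, NaN(SiMe3)2 and dimethyldioxirane are used as stock solutions. Compounds 12, 13 and 14 are racemic with one enantiomer drawn: (2R,3R)-12 leads to (1R,2S)-13 by inversion at C1 and retention at C2, and both centres vanish in step 7.

## Route

Step 1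
Reactants: 1 6-bromovanillin (2-bromo-4-hydroxy-5-methoxybenzaldehyde)
Product: 2 4-(benzyloxy)-2-bromo-5-methoxybenzaldehyde
Conditions: BnBr, K2CO3, DMF, rt
Reagents that add atoms: benzyl bromide, BrCc1ccccc1
Why: Williamson ether synthesis on the only acidic OH; the benzyl ether withstands enolate, dioxirane, Lewis acid and MnO2 and is later removed together with the bromine.

Step 2
Reactants: 3 (2-carboxyethyl)triphenylphosphonium bromide; 4 veratraldehyde (3,4-dimethoxybenzaldehyde)
Product: 6 (E)-4-(3,4-dimethoxyphenyl)but-3-enoic acid, via carboxylate ylide 5 (not isolated)
Conditions: NaN(SiMe3)2 (2.2 equiv), THF, 0 °C; 4, −78 °C to rt; aq. HCl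
Reagents that add atoms: none
Why: Wittig reaction; two equivalents of base form the carboxylate ylide 5, and ylides of this type are known to give mainly the E β,γ-unsaturated acid with aryl aldehydes. Acid–base extraction separates 6 from triphenylphosphine oxide, and the double bond stays conjugated with ring C.

Step 3
Reactants: 6 (E)-4-(3,4-dimethoxyphenyl)but-3-enoic acid
Product: 7 methyl (E)-4-(3,4-dimethoxyphenyl)but-3-enoate
Conditions: MeI, KHCO3, DMF, rt
Reagents that add atoms: iodomethane, CI
Why: O-alkylation of the carboxylate (SN2); the weak base avoids both the acid-induced lactonisation of this electron-rich styrylacetic acid and migration of the double bond.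

Step 4
Reactants: 7 methyl (E)-4-(3,4-dimethoxyphenyl)but-3-enoate; 2 4-(benzyloxy)-2-bromo-5-methoxybenzaldehyde
Product: 11 methyl (2E,3E)-2-{[4-(benzyloxy)-2-bromo-5-methoxyphenyl]methylidene}-4-(3,4-dimethoxyphenyl)but-3-enoate, via lithium dienolate 8 (not isolated), via lithium aldolate 9 (not isolated), via β-acetoxy ester 10 (not isolated)
Conditions: LiN(i-Pr)2, THF, −78 °C; 2; Ac2O, −78 °C to rt; DBU, rt to 40 °C
Reagents that add atoms: none
Why: Aldol condensation in one flask: dienolate 8 adds through its α carbon to the non-enolisable aldehyde, acetic anhydride traps aldolate 9 as acetate 10 (which blocks retro-aldol), and DBU effects E1cB elimination through the doubly activated C2–H. The elimination is expected to place ring A trans to the ester (E), as is usual for α-substituted cinnamates, and the styrenyl alkene is untouched.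

Step 5
Reactants: 11 methyl (2E,3E)-2-{[4-(benzyloxy)-2-bromo-5-methoxyphenyl]methylidene}-4-(3,4-dimethoxyphenyl)but-3-enoate
Product: 12 methyl (E)-3-[4-(benzyloxy)-2-bromo-5-methoxyphenyl]-2-[(2R*,3R*)-3-(3,4-dimethoxyphenyl)oxiran-2-yl]prop-2-enoate (racemic trans epoxide)
Conditions: dimethyldioxirane (1.1 equiv, acetone), CH2Cl2, −20 to 0 °C; evaporate cold, use crude
Reagents that add atoms: dimethyldioxirane, CC1(C)OO1
Why: Dioxirane epoxidation; the electrophilic oxidant selects the electron-rich styrenyl alkene over the ester-bearing trisubstituted one, and concerted syn oxygen transfer to the E alkene gives the trans epoxide. The only by-product is acetone, so the acid-labile epoxide need not see silica or acid.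

Step 6
Reactants: 12 methyl (E)-3-[4-(benzyloxy)-2-bromo-5-methoxyphenyl]-2-[(2R*,3R*)-3-(3,4-dimethoxyphenyl)oxiran-2-yl]prop-2-enoate
Product: 13 methyl (1R*,2S*)-7-(benzyloxy)-5-bromo-1-(3,4-dimethoxyphenyl)-2-hydroxy-8-methoxy-1,2-dihydronaphthalene-3-carboxylate (racemic trans isomer)
Conditions: BF3·OEt2 (0.3 equiv), CH2Cl2 (0.01 M), −78 to −40 °C; Et3N, aq. NaHCO3
Reagents that add atoms: none
Why: BF3 binds the epoxide oxygen and the C1–O bond ionises because the benzylic cation is stabilised by the para methoxy group of ring C; C8a of ring A attacks C1 in an intramolecular Friedel–Crafts alkylation, and loss of the C8a proton restores aromaticity, protonates the C2 oxygen and releases the Lewis acid. The closest known reaction type is the Lewis acid-mediated intramolecular epoxide–arene cyclisation that gives trans 1-aryl-2-tetralols, together with the acid closure of benzylic cations onto an arylidene ring that gives 1-aryl-1,2-dihydronaphthalene lignans. Ring B closes in the 6-endo mode, the nucleophile entering at the distal epoxide carbon so that both epoxide carbons lie in the new ring. C1 is the new stereocentre: attack anti to the departing oxygen (inversion at C1, retention at C2) on the trans epoxide gives the trans 1-aryl-2-ol, and if an open cation intervened the cis isomer would serve equally because C1 and C2 both become sp2 in step 7. Regioselectivity rests on the C5 bromine, which occupies the ring A carbon para to the methoxy group so that only C8a can lose a proton after attack, and on the E acrylate, which holds ring A cis to the epoxide. Chemoselectivity over a Meinwald-type 1,2-shift, over capture of the cation by the ester carbonyl and over acid-induced loss of the C2 hydroxyl from 13 is sought through low temperature, high dilution, sub-stoichiometric Lewis acid and a basic quench; the methyl ester is kept because its carbonyl adduct cannot easily lose an alkyl group and should revert.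

Step 7
Reactants: 13 methyl (1R*,2S*)-7-(benzyloxy)-5-bromo-1-(3,4-dimethoxyphenyl)-2-hydroxy-8-methoxy-1,2-dihydronaphthalene-3-carboxylate
Product: 15 methyl 7-(benzyloxy)-5-bromo-1-(3,4-dimethoxyphenyl)-2-hydroxy-8-methoxynaphthalene-3-carboxylate, via keto tautomer 14 (not isolated)
Conditions: activated MnO2 (excess), CH2Cl2, rt
Reagents that add atoms: none
Why: MnO2 oxidation of the allylic C2 carbinol gives ketone 14, whose C1–H is doubly benzylic and α to the carbonyl, so it should enolise at once to the aromatic naphthol. The neutral heterogeneous oxidant avoids dehydration, and both stereocentres are removed here.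

Step 8
Reactants: 15 methyl 7-(benzyloxy)-5-bromo-1-(3,4-dimethoxyphenyl)-2-hydroxy-8-methoxynaphthalene-3-carboxylate
Product: 17 methyl 1-(3,4-dimethoxyphenyl)-2,7-dihydroxy-8-methoxynaphthalene-3-carboxylate, via debrominated benzyl ether 16 (not isolated)
Conditions: H2 (1 atm), 10% Pd/C, NaOAc, EtOAc–MeOH, rt
Reagents that add atoms: none
Why: Catalytic hydrogenolysis; the aryl C–Br bond should go first (NaOAc takes up HBr), followed by the aryl benzyl ether. Ester, methyl ethers and naphthalene are inert at 1 atm, and no aldehyde is present yet to be reduced.

Step 9
Reactants: 17 methyl 1-(3,4-dimethoxyphenyl)-2,7-dihydroxy-8-methoxynaphthalene-3-carboxylate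
Product: 18 3-(hydroxymethyl)-1-(3,4-dimethoxyphenyl)-8-methoxynaphthalene-2,7-diol
Conditions: LiAlH4 (4 equiv), THF, 0 °C to rt; aq. potassium sodium tartrate (KNaC4H4O6)
Reagents that add atoms: none
Why: Hydride reduction of the ester after deprotonation of both phenols (hence the excess), as in the reduction of salicylates to salicyl alcohols. Keeping to room temperature and a neutral work-up avoids ortho-quinone methide formation and benzylic C–O reduction.

Step 10
Reactants: 18 3-(hydroxymethyl)-1-(3,4-dimethoxyphenyl)-8-methoxynaphthalene-2,7-diol
Product: 19 vitrofolal B (1-(3,4-dimethoxyphenyl)-2,7-dihydroxy-8-methoxynaphthalene-3-carbaldehyde)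
Conditions: activated MnO2, EtOAc, rt
Reagents that add atoms: none
Why: Selective MnO2 oxidation of the benzylic alcohol, as in the conversion of ortho-hydroxybenzyl alcohols to salicylaldehydes. The aldehyde formed is hydrogen-bonded to the C2 hydroxyl and resists further oxidation, and phenols are normally tolerated by this oxidant at room temperature.

## Compound list

1 | 6-bromovanillin (2-bromo-4-hydroxy-5-methoxybenzaldehyde) | COc1cc(C=O)c(Br)cc1O | starting material
2 | 4-(benzyloxy)-2-bromo-5-methoxybenzaldehyde | COc1cc(C=O)c(Br)cc1OCc1ccccc1 | intermediate
3 | (2-carboxyethyl)triphenylphosphonium bromide | OC(=O)CC[P+](c1ccccc1)(c1ccccc1)c1ccccc1.[Br-] | starting material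
4 | veratraldehyde (3,4-dimethoxybenzaldehyde) | COc1ccc(C=O)cc1OC | starting material
5 | sodium 3-(triphenyl-λ5-phosphanylidene)propanoate (carboxylate ylide, not isolated) | [Na+].[O-]C(=O)CC=P(c1ccccc1)(c1ccccc1)c1ccccc1 | intermediate
6 | (E)-4-(3,4-dimethoxyphenyl)but-3-enoic acid | COc1ccc(/C=C/CC(=O)O)cc1OC | intermediate
7 | methyl (E)-4-(3,4-dimethoxyphenyl)but-3-enoate | COc1ccc(/C=C/CC(=O)OC)cc1OC | intermediate
8 | lithium (3E)-1-methoxy-4-(3,4-dimethoxyphenyl)buta-1,3-dien-1-olate (dienolate of 7, not isolated) | [Li+].COC([O-])=C/C=C/c1ccc(OC)c(OC)c1 | intermediate
9 | lithium (E)-1-[4-(benzyloxy)-2-bromo-5-methoxyphenyl]-2-(methoxycarbonyl)-4-(3,4-dimethoxyphenyl)but-3-en-1-olate (diastereomer mixture, not isolated) | [Li+].COC(=O)C(/C=C/c1ccc(OC)c(OC)c1)C([O-])c1cc(OC)c(OCc2ccccc2)cc1Br | intermediate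
10 | methyl (E)-2-{acetoxy[4-(benzyloxy)-2-bromo-5-methoxyphenyl]methyl}-4-(3,4-dimethoxyphenyl)but-3-enoate (diastereomer mixture, not isolated) | COC(=O)C(/C=C/c1ccc(OC)c(OC)c1)C(OC(C)=O)c1cc(OC)c(OCc2ccccc2)cc1Br | intermediate
11 | methyl (2E,3E)-2-{[4-(benzyloxy)-2-bromo-5-methoxyphenyl]methylidene}-4-(3,4-dimethoxyphenyl)but-3-enoate | COC(=O)/C(=C/c1cc(OC)c(OCc2ccccc2)cc1Br)/C=C/c1ccc(OC)c(OC)c1 | intermediate
12 | methyl (E)-3-[4-(benzyloxy)-2-bromo-5-methoxyphenyl]-2-[(2R*,3R*)-3-(3,4-dimethoxyphenyl)oxiran-2-yl]prop-2-enoate (racemic, trans epoxide) | COC(=O)/C(=C/c1cc(OC)c(OCc2ccccc2)cc1Br)[C@H]1O[C@@H]1c1ccc(OC)c(OC)c1 | intermediate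
13 | methyl (1R*,2S*)-7-(benzyloxy)-5-bromo-1-(3,4-dimethoxyphenyl)-2-hydroxy-8-methoxy-1,2-dihydronaphthalene-3-carboxylate (racemic, trans) | COC(=O)C1=Cc2c(Br)cc(OCc3ccccc3)c(OC)c2[C@@H](c2ccc(OC)c(OC)c2)[C@@H]1O | intermediate
14 | methyl 7-(benzyloxy)-5-bromo-1-(3,4-dimethoxyphenyl)-8-methoxy-2-oxo-1,2-dihydronaphthalene-3-carboxylate (racemic, not isolated) | COC(=O)C1=Cc2c(Br)cc(OCc3ccccc3)c(OC)c2[C@@H](c2ccc(OC)c(OC)c2)C1=O | intermediate
15 | methyl 7-(benzyloxy)-5-bromo-1-(3,4-dimethoxyphenyl)-2-hydroxy-8-methoxynaphthalene-3-carboxylate | COC(=O)c1cc2c(Br)cc(OCc3ccccc3)c(OC)c2c(-c2ccc(OC)c(OC)c2)c1O | intermediate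
16 | methyl 7-(benzyloxy)-1-(3,4-dimethoxyphenyl)-2-hydroxy-8-methoxynaphthalene-3-carboxylate (not isolated) | COC(=O)c1cc2ccc(OCc3ccccc3)c(OC)c2c(-c2ccc(OC)c(OC)c2)c1O | intermediate
17 | methyl 1-(3,4-dimethoxyphenyl)-2,7-dihydroxy-8-methoxynaphthalene-3-carboxylate | COC(=O)c1cc2ccc(O)c(OC)c2c(-c2ccc(OC)c(OC)c2)c1O | intermediate
18 | 3-(hydroxymethyl)-1-(3,4-dimethoxyphenyl)-8-methoxynaphthalene-2,7-diol | OCc1cc2ccc(O)c(OC)c2c(-c2ccc(OC)c(OC)c2)c1O | intermediate
19 | vitrofolal B | COc1ccc(-c2c(O)c(C=O)cc3ccc(O)c(OC)c23)cc1OC | target

## Step count and least certain steps

Total step count: 10. Longest linear sequence: 9 steps (steps 2 to 10, from 3 and 4); step 1 is a one-step branch that joins at step 4.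

**Step 6 (key step).** The most likely failure is that the benzylic cation escapes before ring closure. It can do so by a 1,2-hydride or vinyl shift, by attack of the ester carbonyl followed by demethylation, or by ipso attack at the brominated carbon with loss or migration of bromine. The product may also ionise at C2 under the acid and aromatise with loss of the oxygen. The cause is that C8a is activated by only one ortho methoxy group, is flanked on both sides, and is deactivated by conjugation with the acrylate and by the meta bromine. The lability of 12 on handling between steps 5 and 6 belongs to the same risk.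

The fallback sets out from 11 and returns to the route at 15. Upjohn dihydroxylation (catalytic OsO4, N-methylmorpholine N-oxide, aqueous acetone) of the electron-rich styrenyl alkene should give the stable, purifiable syn diol methyl (2E,3R*,4R*)-2-{[4-(benzyloxy)-2-bromo-5-methoxyphenyl]methylidene}-4-(3,4-dimethoxyphenyl)-3,4-dihydroxybutanoate F1. Ionisation of its benzylic hydroxyl with catalytic p-toluenesulfonic acid in hexafluoroisopropanol–CH2Cl2 at 0 °C, the benzylic-alcohol Friedel–Crafts closure long used for aryldihydronaphthalene lignans, should give 13 together with its cis isomer methyl (1S*,2S*)-7-(benzyloxy)-5-bromo-1-(3,4-dimethoxyphenyl)-2-hydroxy-8-methoxy-1,2-dihydronaphthalene-3-carboxylate F2. Both are oxidised under the conditions of step 7 to 15. This cation carries a neutral hydroxyl at C2 and not a boron-bound alkoxide, which lowers the driving force for the hydride shift, and the epoxide is bypassed altogether.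

**Step 4.** The elimination may be non-selective, giving some of the acrylate isomer with ring A cis to the ester, which cannot cyclise. The dienolate may also react partly at its γ carbon, or the aldol addition may revert before acetylation.

The fallback sets out from 7 and returns at 11. It replaces the elimination by an olefination. Dienolate 8 (from 7 with two equivalents of LiN(i-Pr)2) is C-phosphinylated with diethyl chlorophosphite, a trivalent phosphorus electrophile that reacts at carbon, to give methyl (E)-2-(diethoxyphosphanyl)-4-(3,4-dimethoxyphenyl)but-3-enoate F3. Oxidation in the same flask with H2O2 gives methyl (E)-2-(diethoxyphosphoryl)-4-(3,4-dimethoxyphenyl)but-3-enoate F4. Horner–Wadsworth–Emmons reaction of F4 with 2 (NaH, THF, 0 °C to rt) should give 11 with the usual preference for the aryl group trans to the ester.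

**Step 10.** Oxidation of the electron-rich naphthalenediol (quinone formation or oxidative coupling) or ortho-quinone methide formation on the oxidant surface may compete with oxidation of the benzylic alcohol, since two free phenols are present.

The fallback sets out from 17 and returns at 19. Both phenols are protected (NaH, chloromethyl methyl ether, DMF) as methyl 1-(3,4-dimethoxyphenyl)-8-methoxy-2,7-bis(methoxymethoxy)naphthalene-3-carboxylate F5. Reduction with i-Bu2AlH (CH2Cl2, −78 to 0 °C) gives [1-(3,4-dimethoxyphenyl)-8-methoxy-2,7-bis(methoxymethoxy)naphthalen-3-yl]methanol F6. MnO2 oxidation gives 1-(3,4-dimethoxyphenyl)-8-methoxy-2,7-bis(methoxymethoxy)naphthalene-3-carbaldehyde F7, and aqueous HCl in THF removes both acetals to give 19. The redox work is then done on a substrate without free phenols, and acetals cannot migrate to the neighbouring alkoxide.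

**Step 8.** Hydrogenolysis may stall through poisoning of the catalyst by bromide, leaving the benzyl ether in place, or forcing it may begin to saturate the naphthalene.

The fallback sets out from 15 and returns at 17. It separates the two cleavages and uses no hydrogen gas. Homogeneous transfer reduction (Pd(OAc)2, PPh3, HCO2Na, DMF, 80 °C) removes the bromine to give 16, now isolated. BCl3 with pentamethylbenzene as cation scavenger (CH2Cl2, −78 °C) then cleaves the aryl benzyl ether to give 17. This fallback makes no compound outside the list (F0).

## Further compounds

F1 | step 6 | methyl (2E,3R*,4R*)-2-{[4-(benzyloxy)-2-bromo-5-methoxyphenyl]methylidene}-4-(3,4-dimethoxyphenyl)-3,4-dihydroxybutanoate (racemic) | COC(=O)/C(=C/c1cc(OC)c(OCc2ccccc2)cc1Br)[C@@H](O)[C@H](O)c1ccc(OC)c(OC)c1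
F2 | step 6 | methyl (1S*,2S*)-7-(benzyloxy)-5-bromo-1-(3,4-dimethoxyphenyl)-2-hydroxy-8-methoxy-1,2-dihydronaphthalene-3-carboxylate (racemic, cis isomer of 13) | COC(=O)C1=Cc2c(Br)cc(OCc3ccccc3)c(OC)c2[C@H](c2ccc(OC)c(OC)c2)[C@@H]1O
F3 | step 4 | methyl (E)-2-(diethoxyphosphanyl)-4-(3,4-dimethoxyphenyl)but-3-enoate | CCOP(OCC)C(/C=C/c1ccc(OC)c(OC)c1)C(=O)OC
F4 | step 4 | methyl (E)-2-(diethoxyphosphoryl)-4-(3,4-dimethoxyphenyl)but-3-enoate | CCOP(=O)(OCC)C(/C=C/c1ccc(OC)c(OC)c1)C(=O)OC
F5 | step 10 | methyl 1-(3,4-dimethoxyphenyl)-8-methoxy-2,7-bis(methoxymethoxy)naphthalene-3-carboxylate | COCOc1ccc2cc(C(=O)OC)c(OCOC)c(-c3ccc(OC)c(OC)c3)c2c1OC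
F6 | step 10 | [1-(3,4-dimethoxyphenyl)-8-methoxy-2,7-bis(methoxymethoxy)naphthalen-3-yl]methanol | COCOc1ccc2cc(CO)c(OCOC)c(-c3ccc(OC)c(OC)c3)c2c1OC
F7 | step 10 | 1-(3,4-dimethoxyphenyl)-8-methoxy-2,7-bis(methoxymethoxy)naphthalene-3-carbaldehyde | COCOc1ccc2cc(C=O)c(OCOC)c(-c3ccc(OC)c(OC)c3)c2c1OC
F0 | step 8 | none | none
A1 | alternative 1 | 7-(benzyloxy)-1-(4,5-dimethoxycyclohexa-1,4-dien-1-yl)-8-methoxy-2-(methoxymethoxy)naphthalene | COCOc1ccc2ccc(OCc3ccccc3)c(OC)c2c1C1=CCC(OC)=C(OC)C1
A2 | alternative 1 | 7-(benzyloxy)-1-ethynyl-8-methoxy-2-(methoxymethoxy)naphthalene | COCOc1ccc2ccc(OCc3ccccc3)c(OC)c2c1C#C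
A3 | alternative 1 | 2,3-dimethoxybuta-1,3-diene | COC(=C)C(=C)OC
A4 | alternative 2 | 7-(benzyloxy)-3-[(tert-butyldimethylsilyloxy)methyl]-1-(3,4-dimethoxyphenyl)-8-methoxynaphthalen-2-ol | COc1ccc(-c2c(O)c(CO[Si](C)(C)C(C)(C)C)cc3ccc(OCc4ccccc4)c(OC)c23)cc1OC
A5 | alternative 2 | 1-[3-(benzyloxy)-6-[(E)-3-(tert-butyldimethylsilyloxy)prop-1-en-1-yl]-2-methoxyphenyl]-2-diazo-2-(3,4-dimethoxyphenyl)ethan-1-one | COc1ccc(C(=[N+]=[N-])C(=O)c2c(/C=C/CO[Si](C)(C)C(C)(C)C)ccc(OCc3ccccc3)c2OC)cc1OC
A6 | alternative 2 | 2-[3-(benzyloxy)-6-[(E)-3-(tert-butyldimethylsilyloxy)prop-1-en-1-yl]-2-methoxyphenyl]-2-(3,4-dimethoxyphenyl)ethen-1-one (diaryl ketene) | COc1ccc(C(=C=O)c2c(/C=C/CO[Si](C)(C)C(C)(C)C)ccc(OCc3ccccc3)c2OC)cc1OC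
A7 | alternative 3 | ethyl 7-(benzyloxy)-1-(3,4-dimethoxyphenyl)-2-hydroxy-8-methoxy-1,4-dihydronaphthalene-3-carboxylate (enol form, racemic) | CCOC(=O)C1=C(O)C(c2ccc(OC)c(OC)c2)c2c(OC)c(OCc3ccccc3)ccc2C1
A8 | alternative 3 | 6-(benzyloxy)-1-(3,4-dimethoxyphenyl)-7-methoxy-1,3-dihydro-2H-inden-2-one (racemic) | COc1ccc(C2C(=O)Cc3ccc(OCc4ccccc4)c(OC)c32)cc1OC
A9 | alternative 3 | ethyl diazoacetate | CCOC(=O)C=[N+]=[N-]
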